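**Retrosynthetic overview**
1. Target 26 ⇐ desilylation/O-demethylation ⇐ aromatic Claisen rearrangement (7-O-prenyl → 6-(1,1-dimethylallyl)-7-OH) ⇐ (2R)-flavan 23.
2. Ring C (closed last): O1–C2 by Mitsunobu inversion of syn-diol 20. The C3 hydroxyl, bought with methyl (R)-glycidate, sets C2 and is then removed (Barton–McCombie).
3. C2–C1′: chelation-controlled addition of the ring B aryllithium to the lactol of dihydrocoumarin 7. C4–C4a (key bond): blue-light nickel/photoredox reductive coupling of 4-iodoresorcinol with methyl (R)-glycidate, which also closes the lactone (first ring made).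
4. Dihydropyran on ring B (second ring made): aryl Grignard opening of methyl (S)-glycidate, MeMgCl, acid cyclodehydration; the prenyl group comes from a Stille coupling.
5. Ring order: lactone precursor of ring C → chromanol ring on ring B → ring C.

Assumption: methyl (R)- and (S)-glycidate (both sold, serine-derived) are taken as the cheap chiral starting materials; every other reagent and catalyst is achiral.

Step 1
Reactants: 1 4-iodobenzene-1,3-diol; 2 methyl (2R)-oxirane-2-carboxylate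
Product: 5 (3R)-3,7-dihydroxy-3,4-dihydro-2H-chromen-2-one, via iodohydrin 3 (not isolated), via hydroxy ester 4 (not isolated)
Conditions: NiBr2·glyme (10 mol%), 4,4'-di-tert-butyl-2,2'-bipyridine (12 mol%), 4CzIPN (2 mol%), NaI (30 mol%), Hantzsch ester (1.5 equiv), 2,6-lutidine (1.2 equiv), DMA, blue LEDs (450 nm), 25 °C; then TsOH·H2O (5 mol%), PhMe, 80 °C
Reagents that add atoms: none
Why: Proposed new method: a nickel/photoredox cross-electrophile coupling of an unprotected ortho-iodophenol with a glycidic ester, in which lutidinium iodide opens 2 at the unhindered C3 to iodohydrin 3 without touching the stereocenter, low-valent nickel abstracts the iodine to give a primary alkyl radical that is captured by the aryl–nickel species from 1, reductive elimination forges the C4–C4a bond with the blue-light-driven 4CzIPN/Hantzsch ester couple as electron source, and acid then closes the lactone; the closest known reaction type is the nickel/photoredox (or nickel/iodide) reductive coupling of aryl iodides with aliphatic terminal epoxides to linear β-aryl alcohols, here extended to an epoxy ester and a free resorcinol, and the C3 stereocenter is the one bought with 2.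

Step 2
Reactants: 5 (3R)-3,7-dihydroxy-3,4-dihydro-2H-chromen-2-one; 6 1-bromo-3-methylbut-2-ene
Product: 7 (3R)-3-hydroxy-7-[(3-methylbut-2-en-1-yl)oxy]-3,4-dihydro-2H-chromen-2-one
Conditions: K2CO3 (1.1 equiv), acetone, 25 °C
Reagents that add atoms: none
Why: Williamson ether synthesis: carbonate ionises only the phenol (the other ring oxygen is locked in the lactone and the α-hydroxyl is far less acidic), so the prenyl group lands on O7 alone and no stereocenter is touched.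

Step 3
Reactants: 8 5-bromo-2-methoxyphenol; 9 tributyl(3-methylbut-2-en-1-yl)stannane
Product: 10 2-methoxy-5-(3-methylbut-2-en-1-yl)phenol
Conditions: Pd(PPh3)4 (5 mol%), DMF, 90 °C
Reagents that add atoms: none
Why: Stille coupling: the prenylstannane transfers its unsubstituted terminus to the aryl–palladium bromide, giving the linear prenyl arene para to the methoxy group, and the free phenol is tolerated.

Step 4
Reactants: 10 2-methoxy-5-(3-methylbut-2-en-1-yl)phenol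
Product: 11 2,4-dibromo-6-methoxy-3-(3-methylbut-2-en-1-yl)phenol
Conditions: NBS (2.05 equiv), MeCN, −20 to 0 °C, dark
Reagents that add atoms: N-bromosuccinimide, O=C1CCC(=O)N1Br
Why: Electrophilic aromatic substitution: the free phenol directs bromine to its only open ortho and para positions, and in dry MeCN in the dark ring bromination of a phenol is much faster than attack on the trisubstituted alkene.

Step 5
Reactants: 11 2,4-dibromo-6-methoxy-3-(3-methylbut-2-en-1-yl)phenol; 12 methyl (2S)-oxirane-2-carboxylate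
Product: 15 (2S)-1-[5-bromo-2-hydroxy-3-methoxy-6-(3-methylbut-2-en-1-yl)phenyl]-3-methylbutane-2,3-diol, via aryl Grignard reagent 13 (not isolated), via hydroxy ester 14 (not isolated)
Conditions: MeMgCl (1.0 equiv), THF, −20 °C; i-PrMgCl·LiCl (1.1 equiv), 0 °C; CuI (10 mol%), 12, −30 °C; MeMgCl (3.5 equiv), 0 °C; aq NH4Cl
Reagents that add atoms: methylmagnesium chloride, C[Mg]Cl
Why: Chelation-directed bromine–magnesium exchange at the bromide ortho to the magnesium phenoxide, copper-catalysed SN2 opening of the glycidate at C3 (the stereocenter bought with 12 is not touched) and double Grignard addition to the ester give the diol with the (S)-carbinol.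

Step 6
Reactants: 15 (2S)-1-[5-bromo-2-hydroxy-3-methoxy-6-(3-methylbut-2-en-1-yl)phenyl]-3-methylbutane-2,3-diol
Product: 16 (3S)-6-bromo-8-methoxy-2,2-dimethyl-5-(3-methylbut-2-en-1-yl)-3,4-dihydro-2H-chromen-3-ol
Conditions: TsOH·H2O (10 mol%), PhMe, 60 °C
Reagents that add atoms: none
Why: Acid-catalysed cyclodehydration (SN1): the tertiary carbocation is trapped by the ortho phenol in a six-membered ring closure, so the secondary carbinol is not involved and keeps its (S) configuration.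

Step 7
Reactants: 16 (3S)-6-bromo-8-methoxy-2,2-dimethyl-5-(3-methylbut-2-en-1-yl)-3,4-dihydro-2H-chromen-3-ol
Product: 17 {[(3S)-6-bromo-8-methoxy-2,2-dimethyl-5-(3-methylbut-2-en-1-yl)-3,4-dihydro-2H-chromen-3-yl]oxy}(tert-butyl)dimethylsilane
Conditions: TBSOTf, 2,6-lutidine, CH2Cl2, 0 °C
Reagents that add atoms: tert-butyldimethylsilyl trifluoromethanesulfonate, CC(C)(C)[Si](C)(C)OS(=O)(=O)C(F)(F)F
Why: Silyl ether formation with the reactive triflate, needed because the hindered hydroxyl would otherwise quench the aryllithium and compete in the later deoxygenation.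

Step 8
Reactants: 7 (3R)-3-hydroxy-7-[(3-methylbut-2-en-1-yl)oxy]-3,4-dihydro-2H-chromen-2-one; 17 {[(3S)-6-bromo-8-methoxy-2,2-dimethyl-5-(3-methylbut-2-en-1-yl)-3,4-dihydro-2H-chromen-3-yl]oxy}(tert-butyl)dimethylsilane
Product: 20 (1R,2R)-1-[(3S)-3-{[tert-butyl(dimethyl)silyl]oxy}-8-methoxy-2,2-dimethyl-5-(3-methylbut-2-en-1-yl)-3,4-dihydro-2H-chromen-6-yl]-3-{2-hydroxy-4-[(3-methylbut-2-en-1-yl)oxy]phenyl}propane-1,2-diol, via lactol 18 (not isolated), via aryllithium 19 (not isolated)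
Conditions: 7, i-Bu2AlH (2.1 equiv), CH2Cl2, −78 °C; 17, t-BuLi (2.0 equiv), Et2O, −78 °C; combine, −78 to −20 °C; aq potassium sodium tartrate
Reagents that add atoms: none
Why: One-pot partial reduction of the lactone to the aluminium lactolate followed by Cram-chelate-controlled addition of the aryllithium to the derived α-aluminoxy aldehyde: the aryl group enters anti to the CH2Ar residue of the five-membered chelate, so the glycidate-derived carbinol sets the new benzylic carbinol as the syn (1R,2R) diol.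

Step 9
Reactants: 20 (1R,2R)-1-[(3S)-3-{[tert-butyl(dimethyl)silyl]oxy}-8-methoxy-2,2-dimethyl-5-(3-methylbut-2-en-1-yl)-3,4-dihydro-2H-chromen-6-yl]-3-{2-hydroxy-4-[(3-methylbut-2-en-1-yl)oxy]phenyl}propane-1,2-diol
Product: 21 (2S,3R)-2-[(3S)-3-{[tert-butyl(dimethyl)silyl]oxy}-8-methoxy-2,2-dimethyl-5-(3-methylbut-2-en-1-yl)-3,4-dihydro-2H-chromen-6-yl]-7-[(3-methylbut-2-en-1-yl)oxy]-3,4-dihydro-2H-chromen-3-ol
Conditions: PPh3, DIAD, THF, 0 to 25 °C
Reagents that add atoms: none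
Why: Intramolecular Mitsunobu etherification: the phenol displaces the activated benzylic hydroxyl with inversion, giving the 2,3-trans (2S,3R) flavan-3-ol, which is also the thermodynamically favoured isomer, so any ionisation converges on the same product.

Step 10
Reactants: 21 (2S,3R)-2-[(3S)-3-{[tert-butyl(dimethyl)silyl]oxy}-8-methoxy-2,2-dimethyl-5-(3-methylbut-2-en-1-yl)-3,4-dihydro-2H-chromen-6-yl]-7-[(3-methylbut-2-en-1-yl)oxy]-3,4-dihydro-2H-chromen-3-ol
Product: 23 tert-butyl(dimethyl){[(3S)-8-methoxy-2,2-dimethyl-5-(3-methylbut-2-en-1-yl)-6-{(2R)-7-[(3-methylbut-2-en-1-yl)oxy]-3,4-dihydro-2H-chromen-2-yl}-3,4-dihydro-2H-chromen-3-yl]oxy}silane, via thionocarbonate 22 (not isolated)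
Conditions: PhOC(S)Cl, pyridine, DMAP (cat.), CH2Cl2, 25 °C; then Bu3SnH, AIBN (cat.), PhSeSePh (5 mol%), PhMe, 90 °C
Reagents that add atoms: none
Why: Barton–McCombie deoxygenation removes the relay hydroxyl at C3 without touching C2 (its label changes from S to R only because the CIP ranking changes), the selenol formed in situ transferring hydrogen to the C3 radical faster than β-scission of the benzylic C–O bond.

Step 11
Reactants: 23 tert-butyl(dimethyl){[(3S)-8-methoxy-2,2-dimethyl-5-(3-methylbut-2-en-1-yl)-6-{(2R)-7-[(3-methylbut-2-en-1-yl)oxy]-3,4-dihydro-2H-chromen-2-yl}-3,4-dihydro-2H-chromen-3-yl]oxy}silane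
Product: 24 (2R)-2-[(3S)-3-{[tert-butyl(dimethyl)silyl]oxy}-8-methoxy-2,2-dimethyl-5-(3-methylbut-2-en-1-yl)-3,4-dihydro-2H-chromen-6-yl]-6-(2-methylbut-3-en-2-yl)-3,4-dihydro-2H-chromen-7-ol
Conditions: PhNEt2, 185 °C, sealed tube
Reagents that add atoms: none
Why: Aromatic Claisen rearrangement ([3,3]-sigmatropic) of the aryl prenyl ether places the 1,1-dimethylallyl group at C6, the ortho position not squeezed between two oxygens (as in related 2,4-dioxygenated aryl prenyl ethers), and frees the 7-hydroxyl; no stereocenter is involved.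

Step 12
Reactants: 24 (2R)-2-[(3S)-3-{[tert-butyl(dimethyl)silyl]oxy}-8-methoxy-2,2-dimethyl-5-(3-methylbut-2-en-1-yl)-3,4-dihydro-2H-chromen-6-yl]-6-(2-methylbut-3-en-2-yl)-3,4-dihydro-2H-chromen-7-ol
Product: 26 (2R)-2-[(3S)-3,8-dihydroxy-2,2-dimethyl-5-(3-methylbut-2-en-1-yl)-3,4-dihydro-2H-chromen-6-yl]-6-(2-methylbut-3-en-2-yl)-3,4-dihydro-2H-chromen-7-ol, via silyl-free methyl ether 25 (not isolated)
Conditions: Bu4NF, THF, 40 °C; then NaSEt, DMF, 120 °C; aqueous work-up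
Reagents that add atoms: none
Why: Fluoride desilylation followed by SN2 demethylation of the aryl methyl ether with ethanethiolate, conditions that leave the alkenes, the benzylic ether and both stereocenters untouched.

**Compound list**
1 | 4-iodobenzene-1,3-diol (4-iodoresorcinol) | Oc1ccc(I)c(O)c1 | starting material
2 | methyl (2R)-oxirane-2-carboxylate (methyl (R)-glycidate) | COC(=O)[C@H]1CO1 | starting material
3 | methyl (2S)-2-hydroxy-3-iodopropanoate | COC(=O)[C@H](O)CI | intermediate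
4 | methyl (2R)-3-(2,4-dihydroxyphenyl)-2-hydroxypropanoate | COC(=O)[C@H](O)Cc1ccc(O)cc1O | intermediate
5 | (3R)-3,7-dihydroxy-3,4-dihydro-2H-chromen-2-one | O=C1Oc2cc(O)ccc2C[C@H]1O | intermediate
6 | 1-bromo-3-methylbut-2-ene (prenyl bromide) | CC(C)=CCBr | starting material
7 | (3R)-3-hydroxy-7-[(3-methylbut-2-en-1-yl)oxy]-3,4-dihydro-2H-chromen-2-one | O=C1Oc2cc(OCC=C(C)C)ccc2C[C@H]1O | intermediate
8 | 5-bromo-2-methoxyphenol | COc1ccc(Br)cc1O | starting material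
9 | tributyl(3-methylbut-2-en-1-yl)stannane | CCCC[Sn](CCCC)(CCCC)CC=C(C)C | starting material
10 | 2-methoxy-5-(3-methylbut-2-en-1-yl)phenol | COc1ccc(CC=C(C)C)cc1O | intermediate
11 | 2,4-dibromo-6-methoxy-3-(3-methylbut-2-en-1-yl)phenol | COc1cc(Br)c(CC=C(C)C)c(Br)c1O | intermediate
12 | methyl (2S)-oxirane-2-carboxylate (methyl (S)-glycidate) | COC(=O)[C@@H]1CO1 | starting material
13 | {3-bromo-6-[(chloromagnesio)oxy]-5-methoxy-2-(3-methylbut-2-en-1-yl)phenyl}magnesium chloride | COc1cc(Br)c(CC=C(C)C)c([Mg]Cl)c1O[Mg]Cl | intermediate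
14 | methyl (2S)-3-[5-bromo-2-hydroxy-3-methoxy-6-(3-methylbut-2-en-1-yl)phenyl]-2-hydroxypropanoate | COC(=O)[C@@H](O)Cc1c(O)c(OC)cc(Br)c1CC=C(C)C | intermediate
15 | (2S)-1-[5-bromo-2-hydroxy-3-methoxy-6-(3-methylbut-2-en-1-yl)phenyl]-3-methylbutane-2,3-diol | CC(C)(O)[C@@H](O)Cc1c(O)c(OC)cc(Br)c1CC=C(C)C | intermediate
16 | (3S)-6-bromo-8-methoxy-2,2-dimethyl-5-(3-methylbut-2-en-1-yl)-3,4-dihydro-2H-chromen-3-ol | COc1cc(Br)c(CC=C(C)C)c2c1OC(C)(C)[C@@H](O)C2 | intermediate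
17 | {[(3S)-6-bromo-8-methoxy-2,2-dimethyl-5-(3-methylbut-2-en-1-yl)-3,4-dihydro-2H-chromen-3-yl]oxy}(tert-butyl)dimethylsilane | COc1cc(Br)c(CC=C(C)C)c2c1OC(C)(C)[C@@H](O[Si](C)(C)C(C)(C)C)C2 | intermediate
18 | (3R)-7-[(3-methylbut-2-en-1-yl)oxy]-3,4-dihydro-2H-chromene-2,3-diol (lactol, held as its aluminium alkoxide, both C2 epimers) | OC1Oc2cc(OCC=C(C)C)ccc2C[C@H]1O | intermediate
19 | [(3S)-3-{[tert-butyl(dimethyl)silyl]oxy}-8-methoxy-2,2-dimethyl-5-(3-methylbut-2-en-1-yl)-3,4-dihydro-2H-chromen-6-yl]lithium | [Li]c1cc(OC)c2OC(C)(C)[C@@H](O[Si](C)(C)C(C)(C)C)Cc2c1CC=C(C)C | intermediate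
20 | (1R,2R)-1-[(3S)-3-{[tert-butyl(dimethyl)silyl]oxy}-8-methoxy-2,2-dimethyl-5-(3-methylbut-2-en-1-yl)-3,4-dihydro-2H-chromen-6-yl]-3-{2-hydroxy-4-[(3-methylbut-2-en-1-yl)oxy]phenyl}propane-1,2-diol | O[C@@H]([C@H](O)Cc1ccc(OCC=C(C)C)cc1O)c1cc(OC)c2OC(C)(C)[C@@H](O[Si](C)(C)C(C)(C)C)Cc2c1CC=C(C)C | intermediate
21 | (2S,3R)-2-[(3S)-3-{[tert-butyl(dimethyl)silyl]oxy}-8-methoxy-2,2-dimethyl-5-(3-methylbut-2-en-1-yl)-3,4-dihydro-2H-chromen-6-yl]-7-[(3-methylbut-2-en-1-yl)oxy]-3,4-dihydro-2H-chromen-3-ol | O[C@@H]1Cc2ccc(OCC=C(C)C)cc2O[C@H]1c1cc(OC)c2OC(C)(C)[C@@H](O[Si](C)(C)C(C)(C)C)Cc2c1CC=C(C)C | intermediate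
22 | O-{(2S,3R)-2-[(3S)-3-{[tert-butyl(dimethyl)silyl]oxy}-8-methoxy-2,2-dimethyl-5-(3-methylbut-2-en-1-yl)-3,4-dihydro-2H-chromen-6-yl]-7-[(3-methylbut-2-en-1-yl)oxy]-3,4-dihydro-2H-chromen-3-yl} O-phenyl carbonothioate | S=C(Oc1ccccc1)O[C@@H]1Cc2ccc(OCC=C(C)C)cc2O[C@H]1c1cc(OC)c2OC(C)(C)[C@@H](O[Si](C)(C)C(C)(C)C)Cc2c1CC=C(C)C | intermediate
23 | tert-butyl(dimethyl){[(3S)-8-methoxy-2,2-dimethyl-5-(3-methylbut-2-en-1-yl)-6-{(2R)-7-[(3-methylbut-2-en-1-yl)oxy]-3,4-dihydro-2H-chromen-2-yl}-3,4-dihydro-2H-chromen-3-yl]oxy}silane | CC(C)=CCOc1ccc2c(c1)O[C@@H](c1cc(OC)c3OC(C)(C)[C@@H](O[Si](C)(C)C(C)(C)C)Cc3c1CC=C(C)C)CC2 | intermediate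
24 | (2R)-2-[(3S)-3-{[tert-butyl(dimethyl)silyl]oxy}-8-methoxy-2,2-dimethyl-5-(3-methylbut-2-en-1-yl)-3,4-dihydro-2H-chromen-6-yl]-6-(2-methylbut-3-en-2-yl)-3,4-dihydro-2H-chromen-7-ol | C=CC(C)(C)c1cc2c(cc1O)O[C@@H](c1cc(OC)c3OC(C)(C)[C@@H](O[Si](C)(C)C(C)(C)C)Cc3c1CC=C(C)C)CC2 | intermediate
25 | (2R)-2-[(3S)-3-hydroxy-8-methoxy-2,2-dimethyl-5-(3-methylbut-2-en-1-yl)-3,4-dihydro-2H-chromen-6-yl]-6-(2-methylbut-3-en-2-yl)-3,4-dihydro-2H-chromen-7-ol | C=CC(C)(C)c1cc2c(cc1O)O[C@@H](c1cc(OC)c3OC(C)(C)[C@@H](O)Cc3c1CC=C(C)C)CC2 | intermediate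
26 | (2R)-2-[(3S)-3,8-dihydroxy-2,2-dimethyl-5-(3-methylbut-2-en-1-yl)-3,4-dihydro-2H-chromen-6-yl]-6-(2-methylbut-3-en-2-yl)-3,4-dihydro-2H-chromen-7-ol (CNP0323011.2) | C=CC(C)(C)c1cc2c(cc1O)O[C@@H](c1cc(O)c3c(c1CC=C(C)C)C[C@H](O)C(C)(C)O3)CC2 | target

**Totals**
Total step count: 12. Longest linear sequence: 10 steps (8 → 26, steps 3–12); the ring A arm (steps 1–2) joins at step 8.

**Steps most likely to fail, with fallbacks**

Step 1 (the proposed new coupling): the free resorcinol may poison the nickel cycle or be oxidised by the photocatalyst, and iodide opening of the epoxy ester may be slow. The fallback uses known chemistry and sets out from 1. MOMCl/i-Pr2NEt gives 1-iodo-2,4-bis(methoxymethoxy)benzene F1. Iodine–magnesium exchange (i-PrMgCl·LiCl, THF, −20 °C) gives [2,4-bis(methoxymethoxy)phenyl]magnesium chloride F2. This opens 2 at C3 under CuI catalysis (−30 °C) to methyl (2R)-3-[2,4-bis(methoxymethoxy)phenyl]-2-hydroxypropanoate F3. HCl in MeOH removes both acetals to give 4, and TsOH in toluene closes the lactone, so the route is rejoined at 5.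

Step 8 (one-pot reduction and chelation-controlled arylation): over-reduction of the aryl lactone or poor syn selectivity would erode the C2 configuration. The fallback sets out from 7 and 19. After deprotonation of 7 with LiN(SiMe3)2 (1 equiv, −78 °C), 19 adds to the lactone carbonyl to give the α-hydroxy ketone (2R)-1-[(3S)-3-{[tert-butyl(dimethyl)silyl]oxy}-8-methoxy-2,2-dimethyl-5-(3-methylbut-2-en-1-yl)-3,4-dihydro-2H-chromen-6-yl]-2-hydroxy-3-{2-hydroxy-4-[(3-methylbut-2-en-1-yl)oxy]phenyl}propan-1-one F4. Zn(BH4)2 (Et2O, −20 °C) reduces it under chelation control to the anti-diol (1S,2R)-1-[(3S)-3-{[tert-butyl(dimethyl)silyl]oxy}-8-methoxy-2,2-dimethyl-5-(3-methylbut-2-en-1-yl)-3,4-dihydro-2H-chromen-6-yl]-3-{2-hydroxy-4-[(3-methylbut-2-en-1-yl)oxy]phenyl}propane-1,2-diol F5. Brief treatment with TsOH·H2O (2 mol%, CH2Cl2, −20 °C) ionises the para-alkoxybenzylic alcohol, and the phenol closes the ring through the cation with preference for the 2,3-trans ether (minor cis isomer removed by chromatography), so the route is rejoined at 21.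

Step 11 (late Claisen rearrangement): the 8-isomer, loss of the prenyl group or thermal damage at the penultimate stage are possible. The fallback sets out from 7 and does the rearrangement on the small lactone, where isomers are easy to separate:
- PhNEt2 at 185 °C gives (3R)-3,7-dihydroxy-6-(2-methylbut-3-en-2-yl)-3,4-dihydro-2H-chromen-2-one F6.
- NaH (1 equiv)/TBSCl silylates only the phenol to (3R)-7-{[tert-butyl(dimethyl)silyl]oxy}-3-hydroxy-6-(2-methylbut-3-en-2-yl)-3,4-dihydro-2H-chromen-2-one F7.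
- i-Bu2AlH gives the lactol (3R)-7-{[tert-butyl(dimethyl)silyl]oxy}-6-(2-methylbut-3-en-2-yl)-3,4-dihydro-2H-chromene-2,3-diol F8 (not isolated), which with 19 gives the syn-diol (1R,2R)-1-[(3S)-3-{[tert-butyl(dimethyl)silyl]oxy}-8-methoxy-2,2-dimethyl-5-(3-methylbut-2-en-1-yl)-3,4-dihydro-2H-chromen-6-yl]-3-[4-{[tert-butyl(dimethyl)silyl]oxy}-2-hydroxy-5-(2-methylbut-3-en-2-yl)phenyl]propane-1,2-diol F9.
- PPh3/DIAD closes it to (2S,3R)-7-{[tert-butyl(dimethyl)silyl]oxy}-2-[(3S)-3-{[tert-butyl(dimethyl)silyl]oxy}-8-methoxy-2,2-dimethyl-5-(3-methylbut-2-en-1-yl)-3,4-dihydro-2H-chromen-6-yl]-6-(2-methylbut-3-en-2-yl)-3,4-dihydro-2H-chromen-3-ol F10.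
- PhOC(S)Cl/pyridine gives its O-phenyl thionocarbonate F11 (not isolated), and Bu3SnH/AIBN reduces this to the bis-silyl ether of 25 F12.
- Bu4NF removes both silyl groups, so the route is rejoined at 25 for the final demethylation.

Further compounds
F1 | step 1 | 1-iodo-2,4-bis(methoxymethoxy)benzene | COCOc1ccc(I)c(OCOC)c1
F2 | step 1 | [2,4-bis(methoxymethoxy)phenyl]magnesium chloride | COCOc1ccc([Mg]Cl)c(OCOC)c1
F3 | step 1 | methyl (2R)-3-[2,4-bis(methoxymethoxy)phenyl]-2-hydroxypropanoate | COC(=O)[C@H](O)Cc1ccc(OCOC)cc1OCOC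
F4 | step 8 | (2R)-1-[(3S)-3-{[tert-butyl(dimethyl)silyl]oxy}-8-methoxy-2,2-dimethyl-5-(3-methylbut-2-en-1-yl)-3,4-dihydro-2H-chromen-6-yl]-2-hydroxy-3-{2-hydroxy-4-[(3-methylbut-2-en-1-yl)oxy]phenyl}propan-1-one | O=C([C@H](O)Cc1ccc(OCC=C(C)C)cc1O)c1cc(OC)c2OC(C)(C)[C@@H](O[Si](C)(C)C(C)(C)C)Cc2c1CC=C(C)C
F5 | step 8 | (1S,2R)-1-[(3S)-3-{[tert-butyl(dimethyl)silyl]oxy}-8-methoxy-2,2-dimethyl-5-(3-methylbut-2-en-1-yl)-3,4-dihydro-2H-chromen-6-yl]-3-{2-hydroxy-4-[(3-methylbut-2-en-1-yl)oxy]phenyl}propane-1,2-diol | O[C@H]([C@H](O)Cc1ccc(OCC=C(C)C)cc1O)c1cc(OC)c2OC(C)(C)[C@@H](O[Si](C)(C)C(C)(C)C)Cc2c1CC=C(C)C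
F6 | step 11 | (3R)-3,7-dihydroxy-6-(2-methylbut-3-en-2-yl)-3,4-dihydro-2H-chromen-2-one | O=C1Oc2cc(O)c(C(C)(C)C=C)cc2C[C@H]1O
F7 | step 11 | (3R)-7-{[tert-butyl(dimethyl)silyl]oxy}-3-hydroxy-6-(2-methylbut-3-en-2-yl)-3,4-dihydro-2H-chromen-2-one | O=C1Oc2cc(O[Si](C)(C)C(C)(C)C)c(C(C)(C)C=C)cc2C[C@H]1O
F8 | step 11 | (3R)-7-{[tert-butyl(dimethyl)silyl]oxy}-6-(2-methylbut-3-en-2-yl)-3,4-dihydro-2H-chromene-2,3-diol | OC1Oc2cc(O[Si](C)(C)C(C)(C)C)c(C(C)(C)C=C)cc2C[C@H]1O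
F9 | step 11 | (1R,2R)-1-[(3S)-3-{[tert-butyl(dimethyl)silyl]oxy}-8-methoxy-2,2-dimethyl-5-(3-methylbut-2-en-1-yl)-3,4-dihydro-2H-chromen-6-yl]-3-[4-{[tert-butyl(dimethyl)silyl]oxy}-2-hydroxy-5-(2-methylbut-3-en-2-yl)phenyl]propane-1,2-diol | O[C@@H]([C@H](O)Cc1cc(C(C)(C)C=C)c(O[Si](C)(C)C(C)(C)C)cc1O)c1cc(OC)c2OC(C)(C)[C@@H](O[Si](C)(C)C(C)(C)C)Cc2c1CC=C(C)C
F10 | step 11 | (2S,3R)-7-{[tert-butyl(dimethyl)silyl]oxy}-2-[(3S)-3-{[tert-butyl(dimethyl)silyl]oxy}-8-methoxy-2,2-dimethyl-5-(3-methylbut-2-en-1-yl)-3,4-dihydro-2H-chromen-6-yl]-6-(2-methylbut-3-en-2-yl)-3,4-dihydro-2H-chromen-3-ol | O[C@@H]1Cc2cc(C(C)(C)C=C)c(O[Si](C)(C)C(C)(C)C)cc2O[C@H]1c1cc(OC)c2OC(C)(C)[C@@H](O[Si](C)(C)C(C)(C)C)Cc2c1CC=C(C)C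
F11 | step 11 | O-{(2S,3R)-7-{[tert-butyl(dimethyl)silyl]oxy}-2-[(3S)-3-{[tert-butyl(dimethyl)silyl]oxy}-8-methoxy-2,2-dimethyl-5-(3-methylbut-2-en-1-yl)-3,4-dihydro-2H-chromen-6-yl]-6-(2-methylbut-3-en-2-yl)-3,4-dihydro-2H-chromen-3-yl} O-phenyl carbonothioate | S=C(Oc1ccccc1)O[C@@H]1Cc2cc(C(C)(C)C=C)c(O[Si](C)(C)C(C)(C)C)cc2O[C@H]1c1cc(OC)c2OC(C)(C)[C@@H](O[Si](C)(C)C(C)(C)C)Cc2c1CC=C(C)C
F12 | step 11 | tert-butyl{[(2R)-2-[(3S)-3-{[tert-butyl(dimethyl)silyl]oxy}-8-methoxy-2,2-dimethyl-5-(3-methylbut-2-en-1-yl)-3,4-dihydro-2H-chromen-6-yl]-6-(2-methylbut-3-en-2-yl)-3,4-dihydro-2H-chromen-7-yl]oxy}dimethylsilane | C=CC(C)(C)c1cc2c(cc1O[Si](C)(C)C(C)(C)C)O[C@@H](c1cc(OC)c3OC(C)(C)[C@@H](O[Si](C)(C)C(C)(C)C)Cc3c1CC=C(C)C)CC2
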